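The amounts to watch are the micromolar ones: 2.0 µM of free catalyst against 1.3 µM of impurity, beside 1.0 mM of substrate and 2.00 mM of reagent.

| flask | substrate | reagent | free catalyst | impurity | temperature | remark | time |
|---|---|---|---|---|---|---|---|
| north-east | 1 mM | 2 mM | 2 µM | 0.87 µM | 35 °C | run made earlier |  |
| west | 1 mM | 2 mM | 2 µM | 2 µM | 50 °C | run made earlier |  |
| south-west | 1 mM | 2 mM | 4 µM | 1.3 µM | 35 °C | run made earlier |  |
| ash | 1.0 mM | 2.00 mM | 2.0 µM | 1.3 µM | 60 °C |  | 15 min |
| maple | 1.0 mM | 2.00 mM | 2.0 µM | 1.3 µM | 40 °C |  | 15 min |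

| run | time / min | side product / % | catalyst intermediate C / % | substrate / % | target / % |
|---|---|---|---|---|---|
| north-east | 1.33 | 3.1 | 0.9 | 82.9 | 14.5 |
| north-east | 2.00 | 5.3 | 0.4 | 75.3 | 19.2 |
| north-east | 3.00 | 8.4 | 0 | 64.3 | 25.6 |
| north-east | 5.00 | 21.3 | 0 | 38.5 | 39.5 |
| north-east | 10.0 | 32.2 | 1.0 | 4.5 | 62.8 |
| north-east | 15.0 | 35.6 | 0 | 0 | 65.2 |
| west | 0.667 | 0 | 0 | 99.0 | 0.8 |
| west | 2.00 | 0.3 | 0 | 98.2 | 0 |
| west | 3.00 | 1.8 | 0.4 | 99.7 | 0.1 |
| west | 5.00 | 0.9 | 0.2 | 100.2 | 0.2 |
| west | 8.00 | 2.2 | 0.8 | 99.0 | 0 |
| west | 10.0 | 1.4 | 0.2 | 99.8 | 0 |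
| south-west | 3.00 | 15.3 | 0 | 27.0 | 59.6 |
| south-west | 6.00 | 19.1 | 1.9 | 1.0 | 81.3 |
| south-west | 10.0 | 19.6 | 1.8 | 0.4 | 81.1 |
| south-west | 12.0 | 20.0 | 0 | 0.6 | 81.8 |
| south-west | 15.0 | 18.7 | 0.8 | 0.8 | 82.4 |

(standard deviation of a reading: 1 percentage point)

- percentages count the substrate that a species holds: one side product counts as two

- which of these there is most of at the end, counted by the substrate in it, ash (side product / substrate / catalyst intermediate C / target)
- which of these there is most of at the end, counted by the substrate in it, maple (side product / substrate / catalyst intermediate C / target)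
- amount of the one of these that there is most of at the end, in percent of the substrate charged, ash
- amount of the one of these that there is most of at the end, in percent of the substrate charged, maple

First, how much catalyst works? In the west run, with [impurity] equal to [free catalyst] at 2 µM, substrate still reads 99.8% after 10.0 min. That run was also hotter, at 50 °C, so the reading is not clean, but I take it that impurity removes catalyst one for one. I therefore count the working catalyst W, which is [free catalyst] minus [impurity] as charged: 1.13 µM in north-east and 2.70 µM in south-west.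

Second, what does W do to the split? If the catalytic path runs in proportion to W while the side path keeps its own pace, then with each curve replaced by its mean, the end ratio of side product to target goes as one over W. So I define G, the end ratio of side product to target multiplied by W. It reads 0.617 µM in north-east and 0.613 µM in south-west, level at 35 °C although W differs by a factor of 2.39.

Third, what follows for the new flasks? Both have W of 0.700 µM, so this G gives an end ratio of 0.881 and a target share of 53.2%. I commit to that for maple at 40 °C, with target ahead of side product. For ash at 60 °C, no active run gives G, but target loses its lead once G passes W, a rise by a factor of 1.13, so I lean to side product there without a firm amount.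

The forecast, saying “Maple is then a near coin-flip, leaning side product”, gives side product at 62% for ash and side product at 52% for maple, so my reckoning differs from it on which species leads in maple. The flask gives side product at 63.1% in ash and target at 53.6% in maple.

    free catalyst + impurity → spent catalyst (k = 4.70 × 10⁶ M⁻¹ s⁻¹, Ea = 18.0 kJ mol⁻¹)
    reagent + free catalyst ⇌ catalyst intermediate A (K = 480 M⁻¹, k = 2300 M⁻¹ s⁻¹, Ea = 39.0 kJ mol⁻¹, ΔH = −25.0 kJ mol⁻¹)
    substrate + target → side product (k = 3.40 M⁻¹ s⁻¹, Ea = 57.0 kJ mol⁻¹)
    substrate + catalyst intermediate B → catalyst intermediate C (k = 93000 M⁻¹ s⁻¹, Ea = 17.0 kJ mol⁻¹)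
    catalyst intermediate A ⇌ released group + catalyst intermediate B (K = 3.60 × 10⁻⁴ M, k = 11.0 s⁻¹, Ea = 80.0 kJ mol⁻¹, ΔH = −20.0 kJ mol⁻¹)
    catalyst intermediate C → free catalyst + target (k = 130 s⁻¹, Ea = 58.0 kJ mol⁻¹)
    (constants at 40 °C)

Maple's 46.0% of side product puts G at 0.601 µM, level with north-east, while ash puts it at 1.20 µM, about twice that reading. In ash at 1.44 min, substrate enters catalyst intermediate C 1.9 times as fast as it joins target to give side product, a ratio of rates that belongs to that moment. The ash neighbour charged with 0.0034 mM of free catalyst has W of 2.10 µM, so ash's G puts its target at 63.6%, and it stands at 59.7%.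

(The numbers in the tables come from a simulation from invented constants; noise was put on by code.)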